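The numbers in the tables were computed on assumed constants.

A small charge of L, 0.170 M in the delta flask, lies below the charges of the theta, beta and gamma runs, so I keep my books in fractions of the charge and ask where the L stands at 21 h.

| setting | theta | beta | epsilon | gamma | delta |
|---|---|---|---|---|---|
| L | 0.500 M | 0.300 M | 0.500 M | 1.00 M | 0.170 M |
| G |  |  | 0.250 M |  |  |
| time |  |  |  |  | 21 h |

| run | time / h | [G] / M |
|---|---|---|
| theta run | 0.84 | 0.009 |
| theta run | 1.6 | 0.015 |
| theta run | 3.0 | 0.037 |
| theta run | 5.8 | 0.090 |
| theta run | 11 | 0.162 |
| theta run | 21 | 0.214 |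
| beta run | 0.84 | 0.001 |
| beta run | 1.6 | 0.007 |
| beta run | 3.0 | 0.024 |
| beta run | 5.8 | 0.051 |
| beta run | 11 | 0.097 |
| beta run | 21 | 0.131 |
| epsilon run | 0.84 | 0.251 |
| epsilon run | 1.6 | 0.260 |
| epsilon run | 3.0 | 0.286 |
| epsilon run | 5.8 | 0.316 |
| epsilon run | 11 | 0.367 |
| epsilon run | 21 | 0.398 |
| gamma run | 0.84 | 0.010 |
| gamma run | 1.6 | 0.033 |
| gamma run | 3.0 | 0.080 |
| gamma run | 5.8 | 0.177 |
| gamma run | 11 | 0.316 |
| gamma run | 21 | 0.424 |

(readings scatter by 0.004 M)

1. reaction order in [L] at the outset, round the charge of the theta run, defined at two percent of the L turned into G (one fixed amount of G, the same in the runs compared)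
2. G in the delta run at 21 h, as a share of the L charged

- Overall: L -> G.
- Constant volume, constant temperature.
- An order is taken over about fifteen percent of the charge, up and down.

Every reading is of G, so my ledger has two entries, G and what is unread, and the three flasks charged with L and no G give as the first entry at 21 h:

theta: 0.214 M / 0.500 M = 42.8%

beta: 0.131 M / 0.300 M = 43.7%

gamma: 0.424 M / 1.00 M = 42.4%

Their mean is 43.0%, and I call this reading the standing share, the fraction of the L charged that stands as G at 21 h in a flask charged with L and no G. The three values spread over 1.3 percentage points, no wider than the scatter of one beta reading, which is 1.33% of its charge, so I carry the share down to the delta flask and close its books: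

G: 43.0% of 0.170 M = 0.0731 M

unread: 57.0% of the charge

The forecast reads the same runs, “The fractional conversion curves of the theta, beta and gamma runs coincide”, and gives 43% (40.5% to 45.5%) for the delta flask, with an order of 0.6 (0.4 to 0.85).

The delta flask gives 42.7% of its charge at 21 h, and the order comes out at 0.65, on these steps:

    L → Z (0.3449 h⁻¹)
    Z → G (0.08676 h⁻¹)
    G → Qa (0.01562 h⁻¹)
    L → Gy (0.1955 h⁻¹)

The passing of L into Gy moves the readings by 18 times the scatter, as a root mean square, yet the delta value lies 0.30 points below my standing share. In the epsilon flask, charged with 0.500 M of L, the share gives 0.215 M of G from L, so the 0.398 M read at 21 h holds 0.183 M of the 0.250 M of G charged, and the remainder, which the scheme sends to Qa, reads 26.8% of that G.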